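**Retrosynthetic overview**
1. The last C–C bond made is the ArCH2–CH2Ar' bridge. It is cut between two carbons that are both electrophilic in their stable precursors: a benzylic chloride on the finished chromene core and the C=O carbon of a 4-silyloxybenzaldehyde.
2. The aldehyde carbon is reversed into a benzyl-carbanion equivalent as its N–H hydrazone. N2 leaves tracelessly, so no carbonyl group has to be removed afterwards.
3. The benzylic chloride comes from lateral lithiation and chlorination of the 5-methyl group (ortho-toluate) of the chromene ester.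
4. The pyran ring comes from prenal by condensation and oxa-6π closure at the only free ring position of methyl 3-prenylorsellinate. That ester comes from C-prenylation of methyl orsellinate.
5. Ring order: both benzene rings are bought. The 2H-pyran is the only ring formed (step 2), before the bridge.

Assumption: the SMILES holds no stereocentre and no E/Z-stereogenic alkene (the chromene C=C is ring-locked cis), so the target is achiral and needs no enantiocontrol.

**Step 1**
Reactants: 1 methyl 2,4-dihydroxy-6-methylbenzoate (methyl orsellinate); 2 1-bromo-3-methylbut-2-ene (prenyl bromide)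
Product: 3 methyl 2,4-dihydroxy-6-methyl-3-(3-methylbut-2-en-1-yl)benzoate
Conditions: KOH (1.1 equiv), H2O, 2 (1.2 equiv), 0 °C to rt, 16 h
Reagents that add atoms: none
Why: Phenoxide C-alkylation (ortho-allylation of an ambident anion): in water the 4-phenoxide oxygen is hydrogen-bond solvated, so carbon attacks prenyl bromide, and C3, which is ortho to both oxygens and less hindered than C5, is the most nucleophilic ring carbon, giving a moderate yield with the O-ether and bis-alkylated material removed by chromatography.

**Step 2**
Reactants: 3 methyl 2,4-dihydroxy-6-methyl-3-(3-methylbut-2-en-1-yl)benzoate; 4 3-methylbut-2-enal (prenal)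
Product: 6 methyl 7-hydroxy-2,2,5-trimethyl-8-(3-methylbut-2-en-1-yl)-2H-chromene-6-carboxylate, via ortho-quinone methide 5 (not isolated)
Conditions: 4 (2 equiv), ethylenediammonium diacetate (20 mol %), toluene, reflux, 12 h
Reagents that add atoms: none
Why: Knoevenagel-type condensation followed by oxa-6π electrocyclisation (formal [3+3] chromene annulation): C5 is the only free ring carbon, lies ortho to the 4-OH, para to the 2-OH and meta to the ester, so the iminium ion of prenal is attacked there, water is lost to give 5, and 5 can close only onto the C4 oxygen.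

**Step 3**
Reactants: 6 methyl 7-hydroxy-2,2,5-trimethyl-8-(3-methylbut-2-en-1-yl)-2H-chromene-6-carboxylate
Product: 8 methyl 5-(chloromethyl)-7-hydroxy-2,2-dimethyl-8-(3-methylbut-2-en-1-yl)-2H-chromene-6-carboxylate, via dilithio dianion 7 (not isolated)
Conditions: LiN(iPr)2 (2.2 equiv), THF, −78 °C, 45 min; cannula into C2Cl6 (1.5 equiv), THF, −78 °C; AcOH quench, −78 °C to rt
Reagents that add atoms: hexachloroethane, ClC(Cl)(Cl)C(Cl)(Cl)Cl (one Cl, in 8); lithium diisopropylamide, [Li+].CC(C)[N-]C(C)C (Li, in 7 only)
Why: Lateral lithiation of an ortho-toluate followed by halophilic chlorination: after the phenol, the 5-methyl group is the most acidic C–H because its anion is an ester-conjugated ortho-quinodimethane enolate, inverse addition to excess C2Cl6 chlorinates it before it can be alkylated by product, and both alkenes survive because no radical or free electrophilic halogen is present.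

**Step 4**
Reactants: 9 4-hydroxybenzaldehyde
Product: 10 4-(triisopropylsilyloxy)benzaldehyde
Conditions: iPr3SiCl (1.1 equiv), imidazole (2 equiv), DMF, rt, 3 h
Reagents that add atoms: chlorotriisopropylsilane, CC(C)[Si](Cl)(C(C)C)C(C)C
Why: Imidazole-promoted O-silylation masks the phenol, whose phenoxide would otherwise O-benzylate with 8 in step 6, and the bulky silyl group withstands hydrazine and K3PO4.

**Step 5**
Reactants: 10 4-(triisopropylsilyloxy)benzaldehyde
Product: 11 (E)-[4-(triisopropylsilyloxy)benzylidene]hydrazine (the N-unsubstituted hydrazone of 10)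
Conditions: N2H4·H2O (3 equiv), EtOH, 0 °C to rt, 1 h; Et2O/H2O extraction, dry (Na2SO4), concentrate, use the same day
Reagents that add atoms: hydrazine monohydrate, NN.O
Why: Carbonyl–hydrazine condensation: excess hydrazine suppresses azine formation and is washed out so that none remains to attack 8, and the E geometry of the C=N bond is of no consequence because it is lost in step 6.

**Step 6**
Reactants: 8 methyl 5-(chloromethyl)-7-hydroxy-2,2-dimethyl-8-(3-methylbut-2-en-1-yl)-2H-chromene-6-carboxylate; 11 (E)-[4-(triisopropylsilyloxy)benzylidene]hydrazine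
Product: 14 methyl 7-hydroxy-5-[2-(4-hydroxyphenyl)ethyl]-2,2-dimethyl-8-(3-methylbut-2-en-1-yl)-2H-chromene-6-carboxylate, via alkyl diazene 12 (not isolated), via triisopropylsilyl ether 13 (not isolated)
Conditions: Ni(cod)2 (10 mol %), Cy2PCH2CH2PCy2 (12 mol %), K3PO4 (3 equiv), 11 (1.5 equiv), THF, 50 °C, 8 added over 4 h; then Bu4NF (2 equiv), rt, 1 h
Reagents that add atoms: none
Why: Proposed new method: zerovalent nickel inserts into the benzylic C–Cl bond of slowly added 8 faster than 8 can N-alkylate 11, the hydrazone (an aza-enamine whose former aldehyde carbon is now the nucleophile) binds to the divalent benzylnickel species, is deprotonated by K3PO4 and forms the C–C bond at carbon to give diazene 12, which loses N2 in a base-induced Wolff–Kishner-type step and is protonated to the CH2–CH2 bridge of 13 before fluoride frees the phenol; the closest known reaction type is the nickel-catalysed cross-coupling of aldehyde hydrazones (carbonyl-umpolung alkyl-carbanion equivalents) with alkyl and aryl halides, extended here to an ortho-ester benzylic chloride, and the transient stereocentre of 12 disappears because that carbon becomes CH2.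

**Compound list**
1 | methyl 2,4-dihydroxy-6-methylbenzoate (methyl orsellinate) | COC(=O)c1c(C)cc(O)cc1O | starting material
2 | 1-bromo-3-methylbut-2-ene (prenyl bromide) | CC(C)=CCBr | starting material
3 | methyl 2,4-dihydroxy-6-methyl-3-(3-methylbut-2-en-1-yl)benzoate | COC(=O)c1c(C)cc(O)c(CC=C(C)C)c1O | intermediate
4 | 3-methylbut-2-enal (prenal) | CC(C)=CC=O | starting material
5 | ortho-quinone methide: 4-oxo-5-(3-methylbut-2-enylidene)cyclohexadiene form of the C5 condensation product of 3 and 4, exocyclic geometry not fixed, not isolated | COC(=O)C1=C(C)C(=CC=C(C)C)C(=O)C(CC=C(C)C)=C1O | intermediate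
6 | methyl 7-hydroxy-2,2,5-trimethyl-8-(3-methylbut-2-en-1-yl)-2H-chromene-6-carboxylate | COC(=O)c1c(O)c(CC=C(C)C)c2c(c1C)C=CC(C)(C)O2 | intermediate
7 | dilithio dianion of 6 (lithium 7-phenoxide, 5-lithiomethyl), not isolated | [Li+].[Li+].COC(=O)c1c([O-])c(CC=C(C)C)c2c(c1[CH2-])C=CC(C)(C)O2 | intermediate
8 | methyl 5-(chloromethyl)-7-hydroxy-2,2-dimethyl-8-(3-methylbut-2-en-1-yl)-2H-chromene-6-carboxylate | COC(=O)c1c(O)c(CC=C(C)C)c2c(c1CCl)C=CC(C)(C)O2 | intermediate
9 | 4-hydroxybenzaldehyde | O=Cc1ccc(O)cc1 | starting material
10 | 4-(triisopropylsilyloxy)benzaldehyde | CC(C)[Si](Oc1ccc(C=O)cc1)(C(C)C)C(C)C | intermediate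
11 | (E)-[4-(triisopropylsilyloxy)benzylidene]hydrazine | CC(C)[Si](Oc1ccc(/C=N/N)cc1)(C(C)C)C(C)C | intermediate
12 | methyl 5-{2-diazenyl-2-[4-(triisopropylsilyloxy)phenyl]ethyl}-7-hydroxy-2,2-dimethyl-8-(3-methylbut-2-en-1-yl)-2H-chromene-6-carboxylate (racemic, transient, not isolated) | COC(=O)c1c(O)c(CC=C(C)C)c2c(c1CC(N=N)c1ccc(O[Si](C(C)C)(C(C)C)C(C)C)cc1)C=CC(C)(C)O2 | intermediate
13 | methyl 7-hydroxy-2,2-dimethyl-8-(3-methylbut-2-en-1-yl)-5-{2-[4-(triisopropylsilyloxy)phenyl]ethyl}-2H-chromene-6-carboxylate (not isolated) | COC(=O)c1c(O)c(CC=C(C)C)c2c(c1CCc1ccc(O[Si](C(C)C)(C(C)C)C(C)C)cc1)C=CC(C)(C)O2 | intermediate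
14 | methyl 7-hydroxy-5-[2-(4-hydroxyphenyl)ethyl]-2,2-dimethyl-8-(3-methylbut-2-en-1-yl)-2H-chromene-6-carboxylate (achiral) | COC(=O)c1c(O)c(CC=C(C)C)c2c(c1CCc1ccc(O)cc1)C=CC(C)(C)O2 | target

**Total step count:** 6.
**Longest linear sequence:** 4 steps (1 → 3 → 6 → 8 → 14). The side arm 9 → 10 → 11 takes 2 steps before the union.

**Three steps most likely to fail**

Step 6 is the riskiest. The hydrazone NH2 can be N-benzylated by 8 and then close onto the ester to give an isoindolinone. Chloride 8 can homocouple, 11 can simply be reduced to the toluene, and zerovalent nickel may attack the allylic C–O bond of the chromene. The fallback keeps the same bond and polarity but replaces catalysis with a stoichiometric sulfur-stabilised acyl-anion equivalent. It sets out from 10 and 8. Aldehyde 10 with propane-1,3-dithiol and BF3·OEt2 (CH2Cl2, 0 °C) gives 2-[4-(triisopropylsilyloxy)phenyl]-1,3-dithiane F1. Lithiation with nBuLi (THF, −30 °C) and addition of the lithium phenoxide of 8 (pre-formed with LiN(SiMe3)2) gives methyl 7-hydroxy-2,2-dimethyl-8-(3-methylbut-2-en-1-yl)-5-({2-[4-(triisopropylsilyloxy)phenyl]-1,3-dithian-2-yl}methyl)-2H-chromene-6-carboxylate F2. Bu3SnH (2.5 equiv) with 2,2'-azobis(2-methylpropionitrile) in toluene at 80 °C converts both C–S bonds into C–H bonds through benzylic radicals. The unactivated alkenes are left alone. This gives 13, where the fallback comes back to the route, and Bu4NF then gives 14.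

Step 3 is the second risk. The phenoxide lowers the acidity of the 5-methyl group. Product 8 can also be alkylated or deprotonated by unreacted 7, which would give the dimer or the dichloride. The fallback traps the anion with an electrophile whose product is not itself an alkylating agent, and activates it afterwards. It sets out from 6 through 7. Quenching 7 with dimethyl disulfide (−78 °C) gives methyl 7-hydroxy-2,2-dimethyl-8-(3-methylbut-2-en-1-yl)-5-[(methylsulfanyl)methyl]-2H-chromene-6-carboxylate F3. S-Methylation with methyl trifluoromethanesulfonate (CH2Cl2, 0 °C) gives {[7-hydroxy-6-(methoxycarbonyl)-2,2-dimethyl-8-(3-methylbut-2-en-1-yl)-2H-chromen-5-yl]methyl}dimethylsulfonium trifluoromethanesulfonate F4. F4 takes the place of 8 in step 6, because benzylic sulfonium salts add oxidatively to zerovalent nickel. The fallback comes back to the route at 13.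

Step 2 is the third risk. C5 is flanked by the 6-methyl group, and the ring is less nucleophilic than a simple resorcinol, so the condensation may stall. The fallback swaps the intermolecular C–C bond formation for an intramolecular sigmatropic one. It sets out from 3. Selective O-alkylation of the non-chelated 4-OH with 3-chloro-3-methylbut-1-yne (CuCl2 1 mol %, DBU, MeCN, 0 °C) gives methyl 2-hydroxy-6-methyl-3-(3-methylbut-2-en-1-yl)-4-[(2-methylbut-3-yn-2-yl)oxy]benzoate F5. Heating in N,N-diethylaniline at 140–180 °C triggers an aryl propargyl Claisen rearrangement to the only open ortho carbon. A [1,5]-hydrogen shift then gives 5, and oxa-6π closure follows. The fallback comes back to the route at 6.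

**Further compounds**
F1 | step 6 | 2-[4-(triisopropylsilyloxy)phenyl]-1,3-dithiane | CC(C)[Si](Oc1ccc(C2SCCCS2)cc1)(C(C)C)C(C)C
F2 | step 6 | methyl 7-hydroxy-2,2-dimethyl-8-(3-methylbut-2-en-1-yl)-5-({2-[4-(triisopropylsilyloxy)phenyl]-1,3-dithian-2-yl}methyl)-2H-chromene-6-carboxylate | COC(=O)c1c(O)c(CC=C(C)C)c2c(c1CC1(SCCCS1)c1ccc(O[Si](C(C)C)(C(C)C)C(C)C)cc1)C=CC(C)(C)O2
F3 | step 3 | methyl 7-hydroxy-2,2-dimethyl-8-(3-methylbut-2-en-1-yl)-5-[(methylsulfanyl)methyl]-2H-chromene-6-carboxylate | COC(=O)c1c(O)c(CC=C(C)C)c2c(c1CSC)C=CC(C)(C)O2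
F4 | step 3 | {[7-hydroxy-6-(methoxycarbonyl)-2,2-dimethyl-8-(3-methylbut-2-en-1-yl)-2H-chromen-5-yl]methyl}dimethylsulfonium trifluoromethanesulfonate | COC(=O)c1c(O)c(CC=C(C)C)c2c(c1C[S+](C)C)C=CC(C)(C)O2.[O-]S(=O)(=O)C(F)(F)F
F5 | step 2 | methyl 2-hydroxy-6-methyl-3-(3-methylbut-2-en-1-yl)-4-[(2-methylbut-3-yn-2-yl)oxy]benzoate | COC(=O)c1c(C)cc(OC(C)(C)C#C)c(CC=C(C)C)c1O
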